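At the same clock reading the north-west run shows 1.52 times the product percentage of the north run, and the north charge is 1.50 times the north-west charge. Two chemists dispute what that ratio means for the flask below, which has the north-west recipe.

| flask | substrate | gas | initiator | remark | time |
|---|---|---|---|---|---|
| north-west | 0.050 M (fed, over 50 s) | 2.4 mM (held) | 1 mM | the very flask that is asked about, followed so far |  |
| north | 0.075 M (fed, over 50 s) | 2.4 mM (held) | 1 mM | run made earlier |  |
| flask | 0.050 M (fed, over 50 s) | 2.4 mM (held) | 1.0 mM |  | 5.0 min |

north-west run (percent of the substrate charged)

| time / s | product / % | substrate / % |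
|---|---|---|
| 10.0 | 1.3 | 19.5 |
| 20.0 | 3.2 | 38.0 |
| 50.0 | 9.5 | 90.9 |
| 120 | 21.9 | 77.0 |

north run (percent of the substrate charged)

| time / min | product / % | substrate / % |
|---|---|---|
| 0.417 | 3.1 | 47.8 |
| 1.00 | 7.2 | 92.4 |
| 2.00 | 14.4 | 85.4 |
| 5.00 | 38.4 | 61.4 |

(standard deviation of a reading: 0.5 percentage points)

- at the start none of the gas is in solution
- percentages count the whole charge, also what has not yet gone in

1. amount of product in percent of the substrate charged, at 30 s, 2.0 min and 5.0 min

The first chemist says both north-run and north-west product grow at one molar rate, whatever the charge. She reads that rate from the north run between 2.00 min and 5.00 min. She then divides the flask's charge by it and calls the result the clearing time: the time the straight line needs for a whole charge. It is 8.33 min. This is a zero-order picture, and product fraction gains elapsed time over clearing time. From the north-west reading at 120 s she reaches 57.9% at 5.0 min.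

The second chemist holds first order: each run loses a fixed fraction of its substrate per unit time. After the feed, the north-west substrate readings give 0.142 min⁻¹. That closes to 49.7% product at 5.0 min, below her rival. Yet the north run gives her 0.110 min⁻¹, which is not the same constant.

The forecast takes the first side, though with a lower last number than the clearing time gives: 5.3%, 21.8% and 55%. Its ground is that the rate is “essentially zero order in substrate”.

    partner + first chain carrier ⇌ product + second chain carrier (K = 150, k = 1.60 × 10⁶ M⁻¹ s⁻¹)
    substrate + initiating radical → capped initiator + first chain carrier (k = 6.20 × 10⁵ M⁻¹ s⁻¹)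
    initiator → 2 initiating radical (k = 7.20 × 10⁻⁴ s⁻¹)
    gas ⇌ partner, rate k4*(csat - [partner]) (kL = 0.0400 s⁻¹)
    partner → decomposed reagent (k = 0.00390 s⁻¹)
    substrate + second chain carrier → by-product + first chain carrier (k = 67000 M⁻¹ s⁻¹)
    2 second chain carrier → ended chains (k = 8.30 × 10⁷ M⁻¹ s⁻¹)

The flask gives 4.89%, 22.2% and 56.7%, so the forecast holds and the first-order 49.7% falls short. In the flask at 5.00 min, partner stands at 2.82 × 10⁻⁷ M. The 43% of substrate left in the flask then is 3.58 min of straight line at the clearing time. The second chemist's ground lies beyond that line: at 50.0 min the flask's substrate is 0% and partner has risen to 0.00219 M.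

The readings stem from a simulated flask with made-up constants; the scatter is artificial.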